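**Retrosynthetic overview**
1. Last bond: the C3–O ester, cut to an eremophilane alcohol (diosphenol held as its silyl enol ether) and (2Z)-4-(angeloyloxy)-2-methylbut-2-enoic acid, the acid coming from α-methylbutenolide and angelic acid.
2. Skeleton: eremophilane ⇐ 3α,4α-epoxyeudesmane by the biosynthetic 1,2-hydride (C5→C4) and 1,2-methyl (C10→C5) shifts; the epoxide oxygen becomes the C3 oxygen and the C9 oxygen ends as the enol.
3. Rings A and B: both six-membered rings close in one transannular C5–C10 bond formation from a germacra-1(10),4-diene, as in germacrene → eudesmyl cation; a C9 carbinol steers which face closes and is erased later.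
4. Ten-membered ring: taken ready-made as germacrone, hydroxylated enantioselectively at C9 before ring closure.
5. Ring order: ten-membered ring (purchased) → rings A and B together → hydride/methyl shifts; no ring is formed afterwards.

Assumption: germacrone (bulk isolate of Geranium macrorrhizum oil) is accepted as a commercial starting material.
Assumption: the (camphorsulfonyl)oxaziridine enantiomer is chosen to give the 9R alcohol, and the route is written for it.
Numbering: germacrane/eudesmane/eremophilane numbering throughout (C8 = ketone carbon, C7 = isopropylidene-bearing carbon, C14 = methyl on C10, C15 = methyl on C4).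

**Route**

Step 1
Reactants: 1 germacrone
Product: 3 (9R)-9-hydroxygermacrone, via potassium dienolate 2 (not isolated)
Conditions: KN(SiMe3)2, THF, −78 °C; then (camphorsulfonyl)oxaziridine (enantiomer as required for 9R), −78 °C; AcOH quench at −78 °C
Reagents that add atoms: (camphorsulfonyl)oxaziridine (stereochemistry not shown), CC1(C)C2CCC13CS(=O)(=O)N4OC34C2
Why: Kinetic deprotonation can only occur at C9 (the single α-CH2, also allylic), and the chiral N-sulfonyloxaziridine delivers oxygen to one face of the dienolate α-carbon (Davis asymmetric enolate hydroxylation), creating the C9 stereocentre, whose enantiopurity is raised by recrystallisation.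

Step 2
Reactants: 3 (9R)-9-hydroxygermacrone
Product: 4 (5S,9R,10S)-9-hydroxyeudesma-3,7(11)-dien-8-one
Conditions: TsOH·H2O (10 mol%), CH2Cl2, 0 °C; AgNO3–silica chromatography
Reagents that add atoms: none
Why: Proposed new method: protonation at C1 with concerted attack of the C4=C5 olefin on C10 through the chair–chair conformer (the acid-induced transannular germacradiene → eudesmyl cation cyclisation known for germacrone and costunolide) closes both six-membered rings trans, the C9 hydroxyl sitting pseudo-equatorial and hydrogen-bonded to the C8 carbonyl so that only one planar-chiral conformer reacts and C5/C10 are set as 5S,10S, and loss of the axial H-3 gives the Δ3 olefin while the exocyclic isomer re-enters through the same cation.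

Step 3
Reactants: 4 (5S,9R,10S)-9-hydroxyeudesma-3,7(11)-dien-8-one
Product: 5 (5S,9R,10S)-9-[(tert-butyldimethylsilyl)oxy]eudesma-3,7(11)-dien-8-one
Conditions: TBSOTf, 2,6-lutidine, CH2Cl2, −78 → 0 °C
Reagents that add atoms: tert-butyldimethylsilyl triflate, CC(C)(C)[Si](C)(C)OS(=O)(=O)C(F)(F)F
Why: The hindered secondary α-ketol hydroxyl is silylated by the silyl triflate (silyl ether formation), masking the future diosphenol oxygen without touching any stereocentre.

Step 4
Reactants: 5 (5S,9R,10S)-9-[(tert-butyldimethylsilyl)oxy]eudesma-3,7(11)-dien-8-one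
Product: 6 (3R,4S,5R,9R,10S)-9-[(tert-butyldimethylsilyl)oxy]-3,4-epoxyeudesm-7(11)-en-8-one
Conditions: mCPBA (1.1 equiv), CH2Cl2, 0 °C
Reagents that add atoms: 3-chloroperbenzoic acid, OOC(=O)c1cccc(Cl)c1
Why: Prilezhaev epoxidation picks the electron-rich trisubstituted C3=C4 olefin over the enone olefin and attacks the α face, anti to the axial C10 methyl, which fixes C3 as R with its oxygen α.

Step 5
Reactants: 6 (3R,4S,5R,9R,10S)-9-[(tert-butyldimethylsilyl)oxy]-3,4-epoxyeudesm-7(11)-en-8-one
Product: 7 (3R,4R,5R)-9-[(tert-butyldimethylsilyl)oxy]-3-hydroxyeremophila-7(11),9-dien-8-one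
Conditions: BF3·OEt2 (0.3 equiv), CH2Cl2, −78 → −20 °C
Reagents that add atoms: none
Why: Proposed new method: Lewis-acid opening of the epoxide at tertiary C4 gives a cation whose only aligned neighbours in the rigid trans-decalin are the axial H-5α, which shifts to C4 (4R, methyl β), and then the axial 10β-methyl, which shifts to C5 (5R), after which the axial H-9α is lost to give the C9=C10 silyl enol ether conjugated with C8=O, while the C3–O bond stays axial (3R retained) so that H-3 is equatorial and cannot migrate to give a ketone; the closest known reactions are the BF3-induced backbone (Westphalen-type) rearrangements of steroidal epoxides and the acid-induced eudesmane → eremophilane methyl shift of 4,5-epoxyeudesmanes.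

Step 6
Reactants: 8 3-methylfuran-2(5H)-one
Product: 10 4-methoxybenzyl (2Z)-4-hydroxy-2-methylbut-2-enoate, via potassium carboxylate 9 (not isolated)
Conditions: KOH (1.0 equiv), MeOH/H2O, 0 °C; evaporate; 4-MeOC6H4CH2Cl, DMF, rt
Reagents that add atoms: potassium hydroxide, [K+].[OH-]; 4-methoxybenzyl chloride, COc1ccc(CCl)cc1
Why: Saponification of the butenolide followed by carboxylate O-alkylation (SN2) keeps the Z geometry inherited from the ring, and no stereocentre is involved.

Step 7
Reactants: 10 4-methoxybenzyl (2Z)-4-hydroxy-2-methylbut-2-enoate; 11 angelic acid [(2Z)-2-methylbut-2-enoic acid]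
Product: 13 4-methoxybenzyl (2Z)-2-methyl-4-{[(2Z)-2-methylbut-2-enoyl]oxy}but-2-enoate, via angelic mixed anhydride 12 (not isolated)
Conditions: 11, 2,4,6-Cl3C6H2COCl, Et3N, toluene, rt; then 10, DMAP (10 mol%), 0 °C → rt
Reagents that add atoms: none
Why: Yamaguchi esterification of the unhindered primary allylic alcohol is fast at low temperature, so the angelate keeps its Z geometry and lactonisation of 10 does not compete.

Step 8
Reactants: 13 4-methoxybenzyl (2Z)-2-methyl-4-{[(2Z)-2-methylbut-2-enoyl]oxy}but-2-enoate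
Product: 14 (2Z)-2-methyl-4-{[(2Z)-2-methylbut-2-enoyl]oxy}but-2-enoic acid
Conditions: TFA, anisole, CH2Cl2, 0 °C
Reagents that add atoms: none
Why: Acidolysis of the 4-methoxybenzyl ester (benzylic C–O ionisation, cation trapped by anisole) frees the acid without touching the allylic angelate or either Z olefin.

Step 9
Reactants: 7 (3R,4R,5R)-9-[(tert-butyldimethylsilyl)oxy]-3-hydroxyeremophila-7(11),9-dien-8-one; 14 (2Z)-2-methyl-4-{[(2Z)-2-methylbut-2-enoyl]oxy}but-2-enoic acid
Product: 16 (3R,4R,5R)-9-[(tert-butyldimethylsilyl)oxy]-8-oxoeremophila-7(11),9-dien-3-yl (2Z)-2-methyl-4-{[(2Z)-2-methylbut-2-enoyl]oxy}but-2-enoate, via mixed anhydride 15 (not isolated)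
Conditions: 14, 2,4,6-Cl3C6H2COCl, Et3N, toluene, rt; then 7, toluene, 80 °C (no DMAP)
Reagents that add atoms: none
Why: Yamaguchi-type acylation of the equatorial C3 hydroxyl through the mixed anhydride, run thermally without a nucleophilic catalyst, avoids Z→E isomerisation of the two 2-methylbut-2-enoyl units and proceeds with retention at C3, the diosphenol being masked as its silyl ether.

Step 10
Reactants: 16 (3R,4R,5R)-9-[(tert-butyldimethylsilyl)oxy]-8-oxoeremophila-7(11),9-dien-3-yl (2Z)-2-methyl-4-{[(2Z)-2-methylbut-2-enoyl]oxy}but-2-enoate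
Product: 17 (3R,4R,5R)-9-hydroxy-8-oxoeremophila-7(11),9-dien-3-yl (2Z)-2-methyl-4-{[(2Z)-2-methylbut-2-enoyl]oxy}but-2-enoate
Conditions: HF·pyridine, THF, 0 °C
Reagents that add atoms: none
Why: Fluoride-induced Si–O cleavage (desilylation) of the silyl enol ether is far faster than any ester cleavage and releases the hydrogen-bonded diosphenol with no stereocentre affected.

**Compound list**
1 | germacrone, (3E,7E)-3,7-dimethyl-10-(propan-2-ylidene)cyclodeca-3,7-dien-1-one | C/C1=C\CC/C(C)=C/CC(=C(C)C)C(=O)C1 | starting material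
2 | potassium dienolate of germacrone (C8–O−, C8=C9) | C/C1=C\CC/C(C)=C/CC(=C(C)C)C([O-])=C1.[K+] | intermediate
3 | (9R)-9-hydroxygermacrone, (2R,3E,7E)-2-hydroxy-3,7-dimethyl-10-(propan-2-ylidene)cyclodeca-3,7-dien-1-one | C/C1=C\CC/C(C)=C/CC(=C(C)C)C(=O)[C@@H]1O | intermediate
4 | (5S,9R,10S)-9-hydroxyeudesma-3,7(11)-dien-8-one (5α-H, 9β-OH, 10β-Me) | CC1=CCC[C@@]2(C)[C@H]1CC(=C(C)C)C(=O)[C@@H]2O | intermediate
5 | (5S,9R,10S)-9-[(tert-butyldimethylsilyl)oxy]eudesma-3,7(11)-dien-8-one | CC1=CCC[C@@]2(C)[C@H]1CC(=C(C)C)C(=O)[C@@H]2O[Si](C)(C)C(C)(C)C | intermediate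
6 | (3R,4S,5R,9R,10S)-9-[(tert-butyldimethylsilyl)oxy]-3,4-epoxyeudesm-7(11)-en-8-one (3α,4α-epoxide) | C[C@@]12O[C@@H]1CC[C@@]3(C)[C@H]2CC(=C(C)C)C(=O)[C@@H]3O[Si](C)(C)C(C)(C)C | intermediate
7 | (3R,4R,5R)-9-[(tert-butyldimethylsilyl)oxy]-3-hydroxyeremophila-7(11),9-dien-8-one (3α-OH, 4β-Me, 5β-Me) | O[C@@H]1CCC2=C(O[Si](C)(C)C(C)(C)C)C(=O)C(=C(C)C)C[C@]2(C)[C@H]1C | intermediate
8 | 3-methylfuran-2(5H)-one | CC1=CCOC1=O | starting material
9 | potassium (2Z)-4-hydroxy-2-methylbut-2-enoate | C/C(=C/CO)C(=O)[O-].[K+] | intermediate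
10 | 4-methoxybenzyl (2Z)-4-hydroxy-2-methylbut-2-enoate | C/C(=C/CO)C(=O)OCc1ccc(OC)cc1 | intermediate
11 | angelic acid, (2Z)-2-methylbut-2-enoic acid | C/C=C(/C)C(=O)O | starting material
12 | (2Z)-2-methylbut-2-enoic 2,4,6-trichlorobenzoic anhydride | C/C=C(/C)C(=O)OC(=O)c1c(Cl)cc(Cl)cc1Cl | intermediate
13 | 4-methoxybenzyl (2Z)-2-methyl-4-{[(2Z)-2-methylbut-2-enoyl]oxy}but-2-enoate | C/C=C(/C)C(=O)OC/C=C(/C)C(=O)OCc1ccc(OC)cc1 | intermediate
14 | (2Z)-2-methyl-4-{[(2Z)-2-methylbut-2-enoyl]oxy}but-2-enoic acid | C/C=C(/C)C(=O)OC/C=C(/C)C(=O)O | intermediate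
15 | mixed anhydride of 14 with 2,4,6-trichlorobenzoic acid | C/C=C(/C)C(=O)OC/C=C(/C)C(=O)OC(=O)c1c(Cl)cc(Cl)cc1Cl | intermediate
16 | (3R,4R,5R)-9-[(tert-butyldimethylsilyl)oxy]-8-oxoeremophila-7(11),9-dien-3-yl (2Z)-2-methyl-4-{[(2Z)-2-methylbut-2-enoyl]oxy}but-2-enoate | C/C=C(/C)C(=O)OC/C=C(/C)C(=O)O[C@@H]1CCC2=C(O[Si](C)(C)C(C)(C)C)C(=O)C(=C(C)C)C[C@]2(C)[C@H]1C | intermediate
17 | (3R,4R,5R)-9-hydroxy-8-oxoeremophila-7(11),9-dien-3-yl (2Z)-2-methyl-4-{[(2Z)-2-methylbut-2-enoyl]oxy}but-2-enoate (CNP0301409.1) | C/C=C(/C)C(=O)OC/C=C(/C)C(=O)O[C@@H]1CCC2=C(O)C(=O)C(=C(C)C)C[C@]2(C)[C@H]1C | target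

**Totals**
Total steps: 10 (7 on the main line, 3 for the side-chain acid).
Longest linear sequence: 7 steps (1 → 3 → 4 → 5 → 6 → 7 → 16 → 17).

**Steps most likely to fail**

Step 5 is the most likely to fail. The C4 cation may lose a C15 proton to give an allylic alcohol, the C5 cation may lose H-6, and the C9 silyloxy group disfavours the C10 cation. The fallback sets out from 5 and comes back at 16. The C3=C4 olefin of 5 is dihydroxylated on the α face (OsO4 cat., NMO, acetone/H2O) to the cis-diol (3R,4S,5R,9R,10S)-9-[(tert-butyldimethylsilyl)oxy]-3,4-dihydroxyeudesm-7(11)-en-8-one F1. Only its secondary C3 hydroxyl is acylated with acid 14 under the conditions of step 9, giving the hydroxy ester (3R,4S,5R,9R,10S)-9-[(tert-butyldimethylsilyl)oxy]-4-hydroxy-8-oxoeudesm-7(11)-en-3-yl (2Z)-2-methyl-4-{[(2Z)-2-methylbut-2-enoyl]oxy}but-2-enoate F2. The tertiary C4 hydroxyl is then ionised under Westphalen conditions (Ac2O, BF3·OEt2, CH2Cl2, −20 °C). The β-acyloxy cation can neither collapse to a ketone nor re-close to an epoxide, so the same hydride/methyl shifts and loss of H-9 give 16, which continues with step 10.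

Step 2 is the second risk. Proton loss from the eudesmyl cation can give the Δ4(15) and Δ4 isomers beside Δ3, the C9 oxygen slows protonation at C1, and the facial relay from C9 may be incomplete (the minor diastereomer must be removed before C9 can epimerise). The fallback sets out from 3 and comes back at 5. The cyclisation is run in a nucleophilic medium (HClO4 cat., acetone/H2O, 0 °C) so that water traps the C4 cation anti to the new C5–C10 bond, giving the diol (4R,5R,9R,10S)-4,9-dihydroxyeudesm-7(11)-en-8-one F3. Its secondary C9 hydroxyl is silylated (TBSOTf 1.05 equiv, 2,6-lutidine, −78 °C) to (4R,5R,9R,10S)-9-[(tert-butyldimethylsilyl)oxy]-4-hydroxyeudesm-7(11)-en-8-one F4. The equatorial tertiary alcohol, which has no anti-periplanar ring hydrogen, is dehydrated with SOCl2/pyridine to the exocyclic olefin (5S,9R,10S)-9-[(tert-butyldimethylsilyl)oxy]eudesma-4(15),7(11)-dien-8-one F5. The double bond is then moved into ring A with RhCl3·3H2O (cat.) in EtOH at 70 °C to reach 5.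

Step 1 is the third risk. The level of induction of the oxaziridine on a ten-membered dienolate is not assured, and C9 is base-labile. The fallback sets out from 1 and comes back at 3. The dienolate of 1 is hydroxylated with racemic 2-(phenylsulfonyl)-3-phenyloxaziridine to give racemic 9-hydroxygermacrone F6. This is resolved under neutral conditions by preparative supercritical-fluid chromatography on an amylose tris(3,5-dimethylphenylcarbamate) phase, which delivers 3 and its enantiomer (9S)-9-hydroxygermacrone F7, the latter being set aside.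

**Further compounds**
F1 | step 5 | (3R,4S,5R,9R,10S)-9-[(tert-butyldimethylsilyl)oxy]-3,4-dihydroxyeudesm-7(11)-en-8-one | C[C@@]1(O)[C@H](O)CC[C@@]2(C)[C@H]1CC(=C(C)C)C(=O)[C@@H]2O[Si](C)(C)C(C)(C)C
F2 | step 5 | (3R,4S,5R,9R,10S)-9-[(tert-butyldimethylsilyl)oxy]-4-hydroxy-8-oxoeudesm-7(11)-en-3-yl (2Z)-2-methyl-4-{[(2Z)-2-methylbut-2-enoyl]oxy}but-2-enoate | C[C@@]1(O)[C@H](OC(=O)/C(C)=C\COC(=O)/C(C)=C\C)CC[C@@]2(C)[C@H]1CC(=C(C)C)C(=O)[C@@H]2O[Si](C)(C)C(C)(C)C
F3 | step 2 | (4R,5R,9R,10S)-4,9-dihydroxyeudesm-7(11)-en-8-one | C[C@@]1(O)CCC[C@@]2(C)[C@H]1CC(=C(C)C)C(=O)[C@@H]2O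
F4 | step 2 | (4R,5R,9R,10S)-9-[(tert-butyldimethylsilyl)oxy]-4-hydroxyeudesm-7(11)-en-8-one | C[C@@]1(O)CCC[C@@]2(C)[C@H]1CC(=C(C)C)C(=O)[C@@H]2O[Si](C)(C)C(C)(C)C
F5 | step 2 | (5S,9R,10S)-9-[(tert-butyldimethylsilyl)oxy]eudesma-4(15),7(11)-dien-8-one | C=C1CCC[C@@]2(C)[C@H]1CC(=C(C)C)C(=O)[C@@H]2O[Si](C)(C)C(C)(C)C
F6 | step 1 | rac-9-hydroxygermacrone | C/C1=C\CC/C(C)=C/CC(=C(C)C)C(=O)C1O
F7 | step 1 | (9S)-9-hydroxygermacrone | C/C1=C\CC/C(C)=C/CC(=C(C)C)C(=O)[C@H]1O
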